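The dihydropyran ring of the chroman (chroman numbering) is cut twice at once: at the C2–C3 bond of the quaternary carbon and at the aryl ether bond O1–C8a. This gives two fragments of similar size: (5E,9E)-farnesylacetone, whose carbonyl group supplies C2, O1, the C2 methyl group and the trienyl chain, and a 2-(2-fluoroaryl)ethyl Grignard reagent carrying C3, C4 and the MOM-protected catechol ring. In the key step a ligand-controlled 1,2-addition joins C3 to C2 and sets the stereocentre; the tertiary alkoxide O1 then displaces fluoride from C8a in the same flask. The step exploits the 1,4-relationship of nucleophilic C3 and electrophilic C8a (through C4 and C4a), which the C2=O1 carbonyl bridges to the six-membered ring.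

Key step: step 7

Remark on the target: the stereocentre C2 carries O1 > C3 > side-chain CH2 > CH3 and is (S).

Remark on the ligand: L* is 2,4-di-tert-butyl-6-({[trans-2-(dimethylamino)cyclohexyl](methyl)amino}methyl)phenol, CN(C)C1CCCCC1N(C)Cc1cc(C(C)(C)C)cc(C(C)(C)C)c1O; it is recovered unchanged by acid–base extraction. The structure does not show the hand of L*.

The enantiomer of the ligand that directs the Grignard reagent to the Re face of the ketone in the key step is fixed in a pilot run, and the route is written for it.

Step 1
Reactants: 1 4-methylcatechol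
Product: 2 1,2-bis(methoxymethoxy)-4-methylbenzene
Conditions: NaH, MOMCl, THF/DMF, 0 °C to rt
Reagents that add atoms: chloromethyl methyl ether (MOMCl), COCCl
Why: Double Williamson etherification of the catecholate with the reactive α-chloro ether should give the bis-MOM ether, which later directs the ortho-lithiation and survives the organometallic and strongly basic steps.

Step 2
Reactants: 2 1,2-bis(methoxymethoxy)-4-methylbenzene
Product: 4 1-fluoro-2,3-bis(methoxymethoxy)-5-methylbenzene, via aryllithium 3 (not isolated)
Conditions: n-BuLi, TMEDA, THF, −78 to 0 °C; then NFSI, −78 °C to rt; aq. NH4Cl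
Reagents that add atoms: N-fluorobenzenesulfonimide (NFSI), O=S(=O)(c1ccccc1)N(F)S(=O)(=O)c1ccccc1
Why: Directed ortho-metalation should take place at C6, the ortho C–H of a MOM ether that is not flanked by the methyl group, and the aryllithium is then fluorinated by the electrophilic N–F reagent.

Step 3
Reactants: 4 1-fluoro-2,3-bis(methoxymethoxy)-5-methylbenzene
Product: 5 2-bromo-3-fluoro-4,5-bis(methoxymethoxy)-1-methylbenzene
Conditions: NBS, MeCN, 0 °C to rt, dark
Reagents that add atoms: N-bromosuccinimide (NBS), O=C1CCC(=O)N1Br
Why: Electrophilic aromatic bromination should occur para to the C3 MOM ether, between fluorine and methyl, because the only other free position is ortho to that ether and the para position of the second ether is blocked by the methyl group.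

Step 4
Reactants: 5 2-bromo-3-fluoro-4,5-bis(methoxymethoxy)-1-methylbenzene
Product: 7 2-[2-fluoro-3,4-bis(methoxymethoxy)-6-methylphenyl]ethan-1-ol, via arylmagnesium chloride 6 (not isolated)
Conditions: i-PrMgCl·LiCl, THF, 0 °C; then CuI (10 mol %), ethylene oxide, −20 to 0 °C; aq. NH4Cl
Reagents that add atoms: ethylene oxide (oxirane), C1CO1
Why: Bromine–magnesium exchange, helped by the ortho fluorine, should give an aryl Grignard reagent that is stable at or below 0 °C, and its copper-catalysed SN2 opening of ethylene oxide adds C4 and C3 of the target as a primary alcohol.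

Step 5
Reactants: 7 2-[2-fluoro-3,4-bis(methoxymethoxy)-6-methylphenyl]ethan-1-ol
Product: 8 2-(2-bromoethyl)-3-fluoro-4,5-bis(methoxymethoxy)-1-methylbenzene
Conditions: CBr4, PPh3, 2,6-lutidine, CH2Cl2, 0 °C
Reagents that add atoms: carbon tetrabromide, BrC(Br)(Br)Br
Why: Appel reaction, in which bromide displaces the alkoxyphosphonium group by SN2 under buffered, neutral conditions that leave the MOM acetals intact.

Step 6
Reactants: 9 (2E,6E)-farnesyl bromide; 10 ethyl acetoacetate
Product: 13 (5E,9E)-farnesylacetone, via keto ester 11 (not isolated), via keto acid 12 (not isolated)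
Conditions: NaOEt, EtOH, 0 °C to rt; then 2 M aq. NaOH, 50 °C; then dilute HCl to pH 3, 50 °C
Reagents that add atoms: none
Why: Acetoacetic ester synthesis, in which SN2 C-alkylation of the stabilised enolate by the primary allylic bromide keeps both E alkenes, and saponification with decarboxylation of the β-keto acid should give the methyl ketone.

Step 7
Reactants: 8 2-(2-bromoethyl)-3-fluoro-4,5-bis(methoxymethoxy)-1-methylbenzene; 13 (5E,9E)-farnesylacetone
Product: 17 (2S)-7,8-bis(methoxymethoxy)-2,5-dimethyl-2-[(3E,7E)-4,8,12-trimethyltrideca-3,7,11-trien-1-yl]chromane, via Grignard reagent 14 (not isolated), via bromomagnesium alkoxide 15 (not isolated), via potassium alkoxide 16 (not isolated)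
Conditions: 8 (1.3 equiv), Mg, Et2O, rt; add to L* (1.1 equiv, of the handedness that delivers 15, pre-treated with EtMgBr, 1.1 equiv) in toluene, −80 °C; add 13, −80 °C; then KOt-Bu (4 equiv), 18-crown-6, DMPU, 80 °C; aq. NH4Cl
Reagents that add atoms: none
Why: Proposed new method: Grignard reagent 14 should add through C3 to the carbonyl carbon (C2) of 13 inside the magnesium complex of the tridentate N,N,O-ligand, and after exchange of magnesium for potassium the tertiary alkoxide O1 attacks C8a and expels fluoride (addition–elimination, SNAr), so that C2–C3 and O1–C8a form in one flask. The closest known reaction types are the ligand-mediated asymmetric Grignard addition to ketones (shown for aryl alkyl ketones, not for a methyl n-alkyl ketone) and the tandem Grignard addition–SNAr synthesis of chromans (shown for nitro-activated fluoroarenes, not for an alkoxy-substituted one). The pyran ring closes in the 6-exo-trig mode onto C8a, the only ring carbon that O1 can reach through a six-membered transition state and the only one that carries a leaving group, since the other ortho position holds the methyl group. The C2 stereocentre is set under reagent control: the chiral ligand is expected to shield the Si face of the ketone, Re-face attack gives the (S)-alkoxide, and the ring closure does not touch this centre. The step needs facial selectivity between the methyl group and the CH2CH2 arm of 13, for which the substrate offers little bias and which rests on the ligand alone, and 1,2-addition in preference to enolisation, which the low temperature favours; the MOM ethers and the isolated trisubstituted alkenes should be inert to KOt-Bu. The fluoride displacement is made plausible by the C7 alkoxy group, which is meta to C8a and stabilises the Meisenheimer adduct inductively, and by the intramolecular delivery of the alkoxide.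

Step 8
Reactants: 17 (2S)-7,8-bis(methoxymethoxy)-2,5-dimethyl-2-[(3E,7E)-4,8,12-trimethyltrideca-3,7,11-trien-1-yl]chromane
Product: 18 (2S)-2,5-dimethyl-2-[(3E,7E)-4,8,12-trimethyltrideca-3,7,11-trien-1-yl]-3,4-dihydro-2H-chromene-7,8-diol (target)
Conditions: HCl (1.25 M in MeOH), THF, rt, degassed, under argon
Reagents that add atoms: none
Why: Acid-catalysed transacetalisation to methanol should cleave both aryl MOM ethers under conditions too mild to protonate the trisubstituted alkenes or open the chroman, and the stereocentre is not involved.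

Compound list
1 | 4-methylcatechol (4-methylbenzene-1,2-diol) | Cc1ccc(O)c(O)c1 | starting material
2 | 1,2-bis(methoxymethoxy)-4-methylbenzene | Cc1ccc(OCOC)c(OCOC)c1 | intermediate
3 | [2,3-bis(methoxymethoxy)-5-methylphenyl]lithium | Cc1cc([Li])c(OCOC)c(OCOC)c1 | intermediate (not isolated)
4 | 1-fluoro-2,3-bis(methoxymethoxy)-5-methylbenzene | Cc1cc(F)c(OCOC)c(OCOC)c1 | intermediate
5 | 2-bromo-3-fluoro-4,5-bis(methoxymethoxy)-1-methylbenzene | Cc1cc(OCOC)c(OCOC)c(F)c1Br | intermediate
6 | [2-fluoro-3,4-bis(methoxymethoxy)-6-methylphenyl]magnesium chloride | Cc1cc(OCOC)c(OCOC)c(F)c1[Mg]Cl | intermediate (not isolated)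
7 | 2-[2-fluoro-3,4-bis(methoxymethoxy)-6-methylphenyl]ethan-1-ol | Cc1cc(OCOC)c(OCOC)c(F)c1CCO | intermediate
8 | 2-(2-bromoethyl)-3-fluoro-4,5-bis(methoxymethoxy)-1-methylbenzene | Cc1cc(OCOC)c(OCOC)c(F)c1CCBr | intermediate
9 | (2E,6E)-farnesyl bromide ((2E,6E)-1-bromo-3,7,11-trimethyldodeca-2,6,10-triene) | CC(C)=CCC/C(C)=C/CC/C(C)=C/CBr | starting material
10 | ethyl acetoacetate | CCOC(=O)CC(C)=O | starting material
11 | ethyl (4E,8E)-2-acetyl-5,9,13-trimethyltetradeca-4,8,12-trienoate (racemic at C2) | CC(C)=CCC/C(C)=C/CC/C(C)=C/CC(C(C)=O)C(=O)OCC | intermediate (not isolated)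
12 | (4E,8E)-2-acetyl-5,9,13-trimethyltetradeca-4,8,12-trienoic acid (racemic at C2) | CC(C)=CCC/C(C)=C/CC/C(C)=C/CC(C(C)=O)C(=O)O | intermediate (not isolated)
13 | (5E,9E)-farnesylacetone ((5E,9E)-6,10,14-trimethylpentadeca-5,9,13-trien-2-one) | CC(C)=CCC/C(C)=C/CC/C(C)=C/CCC(C)=O | intermediate
14 | {2-[2-fluoro-3,4-bis(methoxymethoxy)-6-methylphenyl]ethyl}magnesium bromide | Cc1cc(OCOC)c(OCOC)c(F)c1CC[Mg]Br | intermediate (not isolated)
15 | bromomagnesium (3S,6E,10E)-1-[2-fluoro-3,4-bis(methoxymethoxy)-6-methylphenyl]-3,7,11,15-tetramethylhexadeca-6,10,14-trien-3-olate | CC(C)=CCC/C(C)=C/CC/C(C)=C/CC[C@@](O[Mg]Br)(C)CCc1c(C)cc(OCOC)c(OCOC)c1F | intermediate (not isolated)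
16 | potassium (3S,6E,10E)-1-[2-fluoro-3,4-bis(methoxymethoxy)-6-methylphenyl]-3,7,11,15-tetramethylhexadeca-6,10,14-trien-3-olate | CC(C)=CCC/C(C)=C/CC/C(C)=C/CC[C@@]([O-])(C)CCc1c(C)cc(OCOC)c(OCOC)c1F.[K+] | intermediate (not isolated)
17 | (2S)-7,8-bis(methoxymethoxy)-2,5-dimethyl-2-[(3E,7E)-4,8,12-trimethyltrideca-3,7,11-trien-1-yl]chromane | CC(C)=CCC/C(C)=C/CC/C(C)=C/CC[C@@]1(C)CCc2c(C)cc(OCOC)c(OCOC)c2O1 | intermediate
18 | (2S)-2,5-dimethyl-2-[(3E,7E)-4,8,12-trimethyltrideca-3,7,11-trien-1-yl]-3,4-dihydro-2H-chromene-7,8-diol | CC(C)=CCC/C(C)=C/CC/C(C)=C/CC[C@@]1(C)CCc2c(C)cc(O)c(O)c2O1 | target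

Total step count: 8.
Longest linear sequence: 7 steps (steps 1, 2, 3, 4, 5, 7 and 8, from 4-methylcatechol); step 6 is a one-step side branch.

Steps most likely to fail

1. Step 7 (bears the label). What may go wrong is poor facial selectivity in the ligand-controlled addition to a ketone whose two arms differ little, which would give low enantiomeric purity, together with slow fluoride displacement on the electron-rich ring. The fallback uses known chemistry only and takes the stereocentre from a Sharpless asymmetric epoxidation; it sets out from aryl bromide 5 and comes back to the route at 17. Purchased (2E,6E,10E)-geranylgeraniol F1 is epoxidised (Ti(OiPr)4, L-(+)-diethyl tartrate, t-BuOOH, 4 Å molecular sieves, CH2Cl2, −20 °C) to the (2S,3S)-epoxy alcohol F2. PPh3, I2 and imidazole should convert this into the epoxy iodide F3, and zinc dust in refluxing EtOH opens F3 reductively to (3S)-geranyllinalool F4, whose carbinol carbon becomes C2 of the target. 9-BBN in THF (2.2 equiv, rt) should hydroborate only the vinyl group to the B-alkyl borane F5, which is coupled in the same flask with 5 (Pd(OAc)2, SPhos, aqueous K3PO4, 60 °C, B-alkyl Suzuki–Miyaura coupling) to the (S)-tertiary alcohol F6. KOt-Bu in DMPU at 80 °C then closes the pyran ring by intramolecular fluoride displacement to 17; in this fallback the two bonds are made in separate steps.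

2. Step 2. What may go wrong is lithiation at the wrong ortho position and transfer of a sulfonyl group in place of fluorine from the N–F reagent, both of which cut the supply of 4. The fallback buys the fluorine with the ring: it sets out from no numbered compound (purchased 5-fluorovanillin F7 takes the place of 1) and comes back to the route at 4. Hydrogenolysis of the aldehyde to the methyl group (H2, Pd/C, AcOH, rt) should give 2-fluoro-6-methoxy-4-methylphenol F8, BBr3 in CH2Cl2 (−78 to 0 °C) should give 3-fluoro-5-methylbenzene-1,2-diol F9, and NaH/MOMCl as in step 1 converts this catechol into 4.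

3. Step 4. What may go wrong is slow bromine–magnesium exchange on the electron-rich, doubly ortho-substituted ring and loss of the ortho-fluoroaryl Grignard reagent by elimination to an aryne on warming. The fallback replaces the organomagnesium route by a cross-coupling; it sets out from 5 and comes back to the route at 7. Palladium-catalysed coupling of 5 with the Reformatsky reagent BrZnCH2CO2t-Bu (Pd(dba)2, XPhos, THF, 60 °C) should give tert-butyl 2-[2-fluoro-3,4-bis(methoxymethoxy)-6-methylphenyl]acetate F10, and LiAlH4 in THF at 0 °C reduces this ester to 7.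

Further compounds
F1 | step 7 | (2E,6E,10E)-geranylgeraniol (purchased) | CC(C)=CCC/C(C)=C/CC/C(C)=C/CC/C(C)=C/CO
F2 | step 7 | [(2S,3S)-3-methyl-3-[(3E,7E)-4,8,12-trimethyltrideca-3,7,11-trien-1-yl]oxiran-2-yl]methanol | CC(C)=CCC/C(C)=C/CC/C(C)=C/CC[C@]1(C)O[C@H]1CO
F3 | step 7 | (2S,3R)-3-(iodomethyl)-2-methyl-2-[(3E,7E)-4,8,12-trimethyltrideca-3,7,11-trien-1-yl]oxirane (iodide in place of the hydroxyl group of F2, both ring centres spatially unchanged) | CC(C)=CCC/C(C)=C/CC/C(C)=C/CC[C@]1(C)O[C@H]1CI
F4 | step 7 | (3S,6E,10E)-geranyllinalool ((3S,6E,10E)-3,7,11,15-tetramethylhexadeca-1,6,10,14-tetraen-3-ol) | CC(C)=CCC/C(C)=C/CC/C(C)=C/CC[C@@](O)(C)C=C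
F5 | step 7 | B-alkyl-9-borabicyclo[3.3.1]nonane adduct of F4 (boron on the former terminal vinyl carbon) | CC(C)=CCC/C(C)=C/CC/C(C)=C/CC[C@@](O)(C)CCB1C2CCCC1CCC2
F6 | step 7 | (3S,6E,10E)-1-[2-fluoro-3,4-bis(methoxymethoxy)-6-methylphenyl]-3,7,11,15-tetramethylhexadeca-6,10,14-trien-3-ol | CC(C)=CCC/C(C)=C/CC/C(C)=C/CC[C@@](O)(C)CCc1c(C)cc(OCOC)c(OCOC)c1F
F7 | step 2 | 5-fluorovanillin (3-fluoro-4-hydroxy-5-methoxybenzaldehyde, purchased) | COc1cc(C=O)cc(F)c1O
F8 | step 2 | 2-fluoro-6-methoxy-4-methylphenol | COc1cc(C)cc(F)c1O
F9 | step 2 | 3-fluoro-5-methylbenzene-1,2-diol | Cc1cc(O)c(O)c(F)c1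
F10 | step 4 | tert-butyl 2-[2-fluoro-3,4-bis(methoxymethoxy)-6-methylphenyl]acetate | Cc1cc(OCOC)c(OCOC)c(F)c1CC(=O)OC(C)(C)C
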